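**Retrosynthetic overview**
1. Target 27 ⇐ diester 26 (saponification). The (2Z)-enoate of 26 ⇐ Ando-type Horner–Wadsworth–Emmons coupling of phosphonate 21 with aldehyde 25, which an ene-reductase makes from enal 24.
2. 21 ⇐ iodide 19 + diaryl phosphonoacetate 20. The (E)-enoate of 19 ⇐ Wittig reaction of aldehyde 12 with ester ylide 16.
3. The (E)-trisubstituted alkene and aldehyde 12 ⇐ Johnson–Claisen rearrangement of allylic alcohol 7 ⇐ lactol 4 + isopropenyl Grignard 5.
4. The single stereocentre ⇐ rhodium/(R)-BINAP-catalysed 1,4-addition of isopropenylboronate 2 to achiral lactone 1.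
5. Rings: none is built. The furan comes in intact with furan-3-carbaldehyde 22, and the lactone ring of 1 is opened in steps 2–3.

Assumption: 2, 5, 8, 13, 20, 22, 23 and the two recombinant enzymes (ene-reductase, formate dehydrogenase) are taken as catalogue items; epimer mixtures at centres that are destroyed later (C2 of 4, C3 of 6 and 7, C2 of 21) are carried on unseparated.

**Route**

Step 1
Reactants: 1 5,6-dihydro-2H-pyran-2-one; 2 4,4,5,5-tetramethyl-2-(prop-1-en-2-yl)-1,3,2-dioxaborolane (3 equiv)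
Product: 3 (4R)-4-(prop-1-en-2-yl)oxan-2-one
Conditions: [RhCl(C2H4)2]2 (2.5 mol %), (R)-BINAP (5.5 mol %), KOH (10 mol %), 1,4-dioxane/H2O 10:1, 60 °C
Reagents that add atoms: none
Why: Rhodium-catalysed asymmetric 1,4-addition (Hayashi–Miyaura reaction): the (R)-BINAP-bound isopropenylrhodium species adds to one enantioface of the s-trans-locked enoate and water protonates the rhodium enolate, which sets C4 as R (the only stereocentre of the target, made from achiral inputs).

Step 2
Reactants: 3 (4R)-4-(prop-1-en-2-yl)oxan-2-one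
Product: 4 (4R)-4-(prop-1-en-2-yl)oxan-2-ol (lactol, both anomers)
Conditions: i-Bu2AlH (1.1 equiv), CH2Cl2, −78 °C; aq. KNaC4H4O6
Reagents that add atoms: none
Why: Partial hydride reduction of a lactone: the aluminium hemiacetal survives at −78 °C and gives the lactol on work-up, leaving C4 untouched.

Step 3
Reactants: 4 (4R)-4-(prop-1-en-2-yl)oxan-2-ol; 5 prop-1-en-2-ylmagnesium bromide (3 equiv)
Product: 6 (5R)-2-methyl-5-(prop-1-en-2-yl)hept-1-ene-3,7-diol (both C3 epimers)
Conditions: THF, 0 °C to rt; aq. NH4Cl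
Reagents that add atoms: none
Why: Grignard addition to the open hydroxy-aldehyde form of the magnesium lactolate; the new carbinol centre forms unselectively, which is harmless because step 5 turns it into an sp2 carbon.

Step 4
Reactants: 6 (5R)-2-methyl-5-(prop-1-en-2-yl)hept-1-ene-3,7-diol
Product: 7 (5R)-7-[(tert-butyldimethylsilyl)oxy]-2-methyl-5-(prop-1-en-2-yl)hept-1-en-3-ol
Conditions: t-BuMe2SiCl (1.05 equiv), imidazole (2 equiv), CH2Cl2, −20 to 0 °C
Reagents that add atoms: tert-butyldimethylsilyl chloride, CC(C)(C)[Si](C)(C)Cl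
Why: Chemoselective silyl ether formation: the unhindered primary hydroxyl reacts much faster than the secondary allylic one next to the 2-methylallyl group.

Step 5
Reactants: 7 (5R)-7-[(tert-butyldimethylsilyl)oxy]-2-methyl-5-(prop-1-en-2-yl)hept-1-en-3-ol; 8 1,1,1-triethoxyethane (5 equiv)
Product: 10 ethyl (4E,7S)-9-[(tert-butyldimethylsilyl)oxy]-4-methyl-7-(prop-1-en-2-yl)non-4-enoate, via ketene acetal 9 (not isolated)
Conditions: EtCO2H (10 mol %), 135 °C, EtOH distilled off
Reagents that add atoms: none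
Why: Johnson–Claisen (orthoester) rearrangement: the chair transition state with the side chain equatorial gives the (E)-trisubstituted alkene and adds the two-carbon ester arm, while the existing stereocentre is not involved (it is now named S only because the substituent priorities change).

Step 6
Reactants: 10 ethyl (4E,7S)-9-[(tert-butyldimethylsilyl)oxy]-4-methyl-7-(prop-1-en-2-yl)non-4-enoate
Product: 11 (4E,7S)-9-[(tert-butyldimethylsilyl)oxy]-4-methyl-7-(prop-1-en-2-yl)non-4-en-1-ol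
Conditions: i-Bu2AlH (2.5 equiv), CH2Cl2, −78 to 0 °C; aq. KNaC4H4O6
Reagents that add atoms: none
Why: Ester-to-alcohol reduction with an aluminium hydride, to which the silyl ether and the isolated alkenes are inert.

Step 7
Reactants: 11 (4E,7S)-9-[(tert-butyldimethylsilyl)oxy]-4-methyl-7-(prop-1-en-2-yl)non-4-en-1-ol
Product: 12 (4E,7S)-9-[(tert-butyldimethylsilyl)oxy]-4-methyl-7-(prop-1-en-2-yl)non-4-enal
Conditions: TEMPO (10 mol %), PhI(OAc)2 (1.1 equiv), CH2Cl2, rt
Reagents that add atoms: none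
Why: Oxoammonium (TEMPO) oxidation of a primary alcohol that stops at the aldehyde and leaves the alkenes and the silyl ether alone.

Step 8
Reactants: 13 5-bromo-2-methylpent-2-ene
Product: 14 (4-methylpent-3-en-1-yl)triphenylphosphonium bromide
Conditions: PPh3 (1.05 equiv), MeCN, reflux
Reagents that add atoms: triphenylphosphine, c1ccc(cc1)P(c1ccccc1)c1ccccc1
Why: SN2 quaternisation of triphenylphosphine by a primary alkyl bromide.

Step 9
Reactants: 14 (4-methylpent-3-en-1-yl)triphenylphosphonium bromide (2 equiv)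
Product: 16 methyl 6-methyl-2-(triphenyl-λ5-phosphanylidene)hept-5-enoate, via ylide 15 (not isolated)
Conditions: n-BuLi (2 equiv), THF, −78 to 0 °C; then ClCO2Me (1 equiv), −78 °C to rt
Reagents that add atoms: methyl chloroformate, COC(=O)Cl
Why: C-acylation of a non-stabilised ylide with a chloroformate followed by transylidation (Bestmann method): the second equivalent of 15 deprotonates the acylphosphonium salt to give the ester-stabilised ylide.

Step 10
Reactants: 12 (4E,7S)-9-[(tert-butyldimethylsilyl)oxy]-4-methyl-7-(prop-1-en-2-yl)non-4-enal; 16 methyl 6-methyl-2-(triphenyl-λ5-phosphanylidene)hept-5-enoate (1.5 equiv)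
Product: 17 methyl (2E,6E,9S)-11-[(tert-butyldimethylsilyl)oxy]-6-methyl-2-(4-methylpent-3-en-1-yl)-9-(prop-1-en-2-yl)undeca-2,6-dienoate
Conditions: toluene, 100 °C
Reagents that add atoms: none
Why: Wittig olefination with an α-substituted ester-stabilised ylide, which places the aldehyde chain trans to the ester (E-selective, as is usual for stabilised ylides).

Step 11
Reactants: 17 methyl (2E,6E,9S)-11-[(tert-butyldimethylsilyl)oxy]-6-methyl-2-(4-methylpent-3-en-1-yl)-9-(prop-1-en-2-yl)undeca-2,6-dienoate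
Product: 18 methyl (2E,6E,9S)-11-hydroxy-6-methyl-2-(4-methylpent-3-en-1-yl)-9-(prop-1-en-2-yl)undeca-2,6-dienoate
Conditions: Bu4NF (1.2 equiv), THF, 0 °C to rt
Reagents that add atoms: none
Why: Fluoride-induced cleavage of the silyl ether, driven by the strong Si–F bond; the conjugated ester and the alkenes are unaffected.

Step 12
Reactants: 18 methyl (2E,6E,9S)-11-hydroxy-6-methyl-2-(4-methylpent-3-en-1-yl)-9-(prop-1-en-2-yl)undeca-2,6-dienoate
Product: 19 methyl (2E,6E,9S)-11-iodo-6-methyl-2-(4-methylpent-3-en-1-yl)-9-(prop-1-en-2-yl)undeca-2,6-dienoate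
Conditions: I2 (1.3 equiv), PPh3 (1.3 equiv), imidazole (1.6 equiv), CH2Cl2, 0 °C
Reagents that add atoms: iodine, II
Why: Appel-type iodination (Garegg–Samuelsson conditions): the alkoxyphosphonium ion is displaced by iodide in an SN2 reaction at the primary carbon.

Step 13
Reactants: 19 methyl (2E,6E,9S)-11-iodo-6-methyl-2-(4-methylpent-3-en-1-yl)-9-(prop-1-en-2-yl)undeca-2,6-dienoate; 20 ethyl 2-[bis(2-methylphenoxy)phosphoryl]acetate (3 equiv)
Product: 21 1-ethyl 13-methyl (5R,7E,11E)-2-[bis(2-methylphenoxy)phosphoryl]-8-methyl-12-(4-methylpent-3-en-1-yl)-5-(prop-1-en-2-yl)trideca-7,11-dienedioate (both C2 epimers)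
Conditions: NaH (2.8 equiv), DMSO, rt; then 19, rt to 45 °C
Reagents that add atoms: none
Why: SN2 C-alkylation of the sodium salt of the phosphonoacetate by the primary iodide, with excess anion to suppress dialkylation; the new C2 centre is irrelevant because it becomes sp2 in step 16.

Step 14
Reactants: 22 furan-3-carbaldehyde; 23 2-(triphenyl-λ5-phosphanylidene)acetaldehyde
Product: 24 (2E)-3-(furan-3-yl)prop-2-enal
Conditions: toluene, 80 °C
Reagents that add atoms: none
Why: Wittig reaction with a formyl-stabilised ylide, giving the (E)-enal by two-carbon homologation.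

Step 15
Reactants: 24 (2E)-3-(furan-3-yl)prop-2-enal
Product: 25 3-(furan-3-yl)propanal
Conditions: ene-reductase (Old Yellow Enzyme family), NAD+ (cat.), formate dehydrogenase, HCO2Na (3 equiv), KH2PO4/K2HPO4 buffer pH 7.0, DMSO (5 vol %), 30 °C
Reagents that add atoms: none
Why: Biocatalytic conjugate reduction by an ene-reductase (flavin-dependent oxidoreductase): hydride from the reduced flavin adds to C3 and a proton to C2 of the activated alkene only, so the aldehyde and the furan ring, which metal-catalysed hydrogenation or hydride reagents would endanger, stay intact.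

Step 16
Reactants: 21 1-ethyl 13-methyl (5R,7E,11E)-2-[bis(2-methylphenoxy)phosphoryl]-8-methyl-12-(4-methylpent-3-en-1-yl)-5-(prop-1-en-2-yl)trideca-7,11-dienedioate; 25 3-(furan-3-yl)propanal (1.3 equiv)
Product: 26 1-ethyl 13-methyl (2Z,5R,7E,11E)-2-[3-(furan-3-yl)propylidene]-8-methyl-12-(4-methylpent-3-en-1-yl)-5-(prop-1-en-2-yl)trideca-7,11-dienedioate
Conditions: NaH (1.0 equiv), THF, 0 °C; then 25, −78 to 0 °C
Reagents that add atoms: none
Why: Ando-type (Z)-selective Horner–Wadsworth–Emmons olefination: the electron-poor diaryl phosphonate makes elimination from the kinetically formed adduct fast, which places the aldehyde chain cis to the ester (2Z); the minor isomer is removed by chromatography.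

Step 17
Reactants: 26 1-ethyl 13-methyl (2Z,5R,7E,11E)-2-[3-(furan-3-yl)propylidene]-8-methyl-12-(4-methylpent-3-en-1-yl)-5-(prop-1-en-2-yl)trideca-7,11-dienedioate
Product: 27 (2Z,5R,7E,11E)-2-[3-(furan-3-yl)propylidene]-8-methyl-12-(4-methylpent-3-en-1-yl)-5-(prop-1-en-2-yl)trideca-7,11-dienedioic acid
Conditions: LiOH·H2O (10 equiv), THF/MeOH/H2O 3:1:1, 45 °C; then 1 M HCl to pH 3, 0 °C
Reagents that add atoms: lithium hydroxide, [Li+].[OH-]
Why: Saponification of the two conjugated esters by acyl substitution; the stereocentre bears no acidic hydrogen and the brief, cold acidification spares the furan and the alkenes.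

**Compound list**
1 | 5,6-dihydro-2H-pyran-2-one | O=C1C=CCCO1 | starting material
2 | 4,4,5,5-tetramethyl-2-(prop-1-en-2-yl)-1,3,2-dioxaborolane (isopropenylboronic acid pinacol ester) | CC(=C)B1OC(C)(C)C(C)(C)O1 | starting material
3 | (4R)-4-(prop-1-en-2-yl)oxan-2-one | C=C(C)[C@@H]1CCOC(=O)C1 | intermediate
4 | (4R)-4-(prop-1-en-2-yl)oxan-2-ol (both anomers) | C=C(C)[C@@H]1CCOC(O)C1 | intermediate
5 | prop-1-en-2-ylmagnesium bromide | C=C(C)[Mg]Br | starting material
6 | (5R)-2-methyl-5-(prop-1-en-2-yl)hept-1-ene-3,7-diol (both C3 epimers) | C=C(C)[C@@H](CC(O)C(C)=C)CCO | intermediate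
7 | (5R)-7-[(tert-butyldimethylsilyl)oxy]-2-methyl-5-(prop-1-en-2-yl)hept-1-en-3-ol (both C3 epimers) | C=C(C)[C@@H](CC(O)C(C)=C)CCO[Si](C)(C)C(C)(C)C | intermediate
8 | 1,1,1-triethoxyethane (triethyl orthoacetate) | CC(OCC)(OCC)OCC | starting material
9 | tert-butyl{[(3R)-5-[(1-ethoxyethenyl)oxy]-6-methyl-3-(prop-1-en-2-yl)hept-6-en-1-yl]oxy}dimethylsilane (ketene acetal, not isolated) | C=C(C)[C@@H](CC(OC(=C)OCC)C(C)=C)CCO[Si](C)(C)C(C)(C)C | intermediate
10 | ethyl (4E,7S)-9-[(tert-butyldimethylsilyl)oxy]-4-methyl-7-(prop-1-en-2-yl)non-4-enoate | C=C(C)[C@@H](C/C=C(\C)CCC(=O)OCC)CCO[Si](C)(C)C(C)(C)C | intermediate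
11 | (4E,7S)-9-[(tert-butyldimethylsilyl)oxy]-4-methyl-7-(prop-1-en-2-yl)non-4-en-1-ol | C=C(C)[C@@H](C/C=C(\C)CCCO)CCO[Si](C)(C)C(C)(C)C | intermediate
12 | (4E,7S)-9-[(tert-butyldimethylsilyl)oxy]-4-methyl-7-(prop-1-en-2-yl)non-4-enal | C=C(C)[C@@H](C/C=C(\C)CCC=O)CCO[Si](C)(C)C(C)(C)C | intermediate
13 | 5-bromo-2-methylpent-2-ene | CC(C)=CCCBr | starting material
14 | (4-methylpent-3-en-1-yl)triphenylphosphonium bromide | CC(C)=CCC[P+](c1ccccc1)(c1ccccc1)c1ccccc1.[Br-] | intermediate
15 | (4-methylpent-3-en-1-ylidene)triphenyl-λ5-phosphane (ylide, not isolated) | CC(C)=CCC=P(c1ccccc1)(c1ccccc1)c1ccccc1 | intermediate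
16 | methyl 6-methyl-2-(triphenyl-λ5-phosphanylidene)hept-5-enoate | COC(=O)C(CCC=C(C)C)=P(c1ccccc1)(c1ccccc1)c1ccccc1 | intermediate
17 | methyl (2E,6E,9S)-11-[(tert-butyldimethylsilyl)oxy]-6-methyl-2-(4-methylpent-3-en-1-yl)-9-(prop-1-en-2-yl)undeca-2,6-dienoate | C=C(C)[C@@H](C/C=C(\C)CC/C=C(\CCC=C(C)C)C(=O)OC)CCO[Si](C)(C)C(C)(C)C | intermediate
18 | methyl (2E,6E,9S)-11-hydroxy-6-methyl-2-(4-methylpent-3-en-1-yl)-9-(prop-1-en-2-yl)undeca-2,6-dienoate | C=C(C)[C@@H](C/C=C(\C)CC/C=C(\CCC=C(C)C)C(=O)OC)CCO | intermediate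
19 | methyl (2E,6E,9S)-11-iodo-6-methyl-2-(4-methylpent-3-en-1-yl)-9-(prop-1-en-2-yl)undeca-2,6-dienoate | C=C(C)[C@@H](C/C=C(\C)CC/C=C(\CCC=C(C)C)C(=O)OC)CCI | intermediate
20 | ethyl 2-[bis(2-methylphenoxy)phosphoryl]acetate | CCOC(=O)CP(=O)(Oc1ccccc1C)Oc1ccccc1C | starting material
21 | 1-ethyl 13-methyl (5R,7E,11E)-2-[bis(2-methylphenoxy)phosphoryl]-8-methyl-12-(4-methylpent-3-en-1-yl)-5-(prop-1-en-2-yl)trideca-7,11-dienedioate (both C2 epimers) | C=C(C)[C@@H](C/C=C(\C)CC/C=C(\CCC=C(C)C)C(=O)OC)CCC(C(=O)OCC)P(=O)(Oc1ccccc1C)Oc1ccccc1C | intermediate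
22 | furan-3-carbaldehyde | O=Cc1ccoc1 | starting material
23 | 2-(triphenyl-λ5-phosphanylidene)acetaldehyde | O=CC=P(c1ccccc1)(c1ccccc1)c1ccccc1 | starting material
24 | (2E)-3-(furan-3-yl)prop-2-enal | O=C/C=C/c1ccoc1 | intermediate
25 | 3-(furan-3-yl)propanal | O=CCCc1ccoc1 | intermediate
26 | 1-ethyl 13-methyl (2Z,5R,7E,11E)-2-[3-(furan-3-yl)propylidene]-8-methyl-12-(4-methylpent-3-en-1-yl)-5-(prop-1-en-2-yl)trideca-7,11-dienedioate | C=C(C)[C@@H](C/C=C(\C)CC/C=C(\CCC=C(C)C)C(=O)OC)CC/C(=C/CCc1ccoc1)C(=O)OCC | intermediate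
27 | (2Z,5R,7E,11E)-2-[3-(furan-3-yl)propylidene]-8-methyl-12-(4-methylpent-3-en-1-yl)-5-(prop-1-en-2-yl)trideca-7,11-dienedioic acid | C=C(C)[C@@H](C/C=C(\C)CC/C=C(\CCC=C(C)C)C(=O)O)CC/C(=C/CCc1ccoc1)C(=O)O | target

**Step count and risks**
Total steps: 17. Longest linear sequence: 13 steps (1 to 27 through steps 1–7, 10–13, 16 and 17); steps 8–9 and 14–15 are side branches.

The three steps most likely to fail are steps 1, 13 and 16.

Step 1 may suffer from protodeboronation of the 1,1-disubstituted alkenylboronate, slow addition to the lactone or eroded enantioselectivity. The fallback sets out from 1 and 5 and comes back to the route at lactol 4; it sets the stereocentre by enzymatic desymmetrisation instead. CuBr·SMe2-catalysed conjugate addition of 5 to 1 (THF, −40 °C) gives racemic 4-(prop-1-en-2-yl)oxan-2-one F1. LiAlH4 reduces it to the achiral, prochiral 3-(prop-1-en-2-yl)pentane-1,5-diol F2. A lipase (serine hydrolase, chosen by screening; vinyl acetate, t-BuOMe, rt) acetylates one enantiotopic hydroxyethyl arm to give (3S)-5-hydroxy-3-(prop-1-en-2-yl)pentyl acetate F3. TEMPO/PhI(OAc)2 oxidation of the free arm gives (3R)-5-oxo-3-(prop-1-en-2-yl)pentyl acetate F4, and K2CO3/MeOH removes the acetate so that the hydroxy aldehyde closes to 4.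

Step 13 is at risk because the diaryl phosphonoacetate anion is a weak nucleophile and the alkylation may stall or give elimination. The fallback sets out from 19 and comes back at 21; it forms the C–C bond with a more nucleophilic phosphonate and builds the aryl phosphonate afterwards. The sodium salt of triethyl phosphonoacetate (NaH, THF/DMF, 50 °C) is alkylated by 19 to give the diethyl phosphonate F5. Me3SiBr (CH2Cl2, 0 °C) converts it into the bis(trimethylsilyl) phosphonate F6, (COCl)2 with catalytic DMF gives the phosphonic dichloride F7, and 2-methylphenol/Et3N installs the two aryloxy groups to give 21.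

Step 16 may give an unsatisfactory Z:E ratio with the α-branched phosphonate. The fallback sets out from 25 and 19 and comes back at 26; it fixes the geometry by stereospecific cross-coupling instead of olefination. Aldehyde 25 with dimethyl (1-diazo-2-oxopropyl)phosphonate and K2CO3 in MeOH gives 3-(but-3-yn-1-yl)furan F8. Deprotonation with n-BuLi and acylation with ClCO2Et gives ethyl 5-(furan-3-yl)pent-2-ynoate F9. Syn-hydrostannation with Bu3SnH and Pd(PPh3)4 gives ethyl (2E)-5-(furan-3-yl)-2-(tributylstannyl)pent-2-enoate F10, and I2 converts it with retention into ethyl (2E)-5-(furan-3-yl)-2-iodopent-2-enoate F11. Iodide 19 is turned with Zn and LiCl in THF into the alkylzinc iodide F12, and Negishi coupling of F12 with F11 (Pd(OAc)2, SPhos, THF, rt) proceeds with retention of alkene geometry to give 26.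

**Further compounds**
F1 | step 1 | 4-(prop-1-en-2-yl)oxan-2-one (racemic) | C=C(C)C1CCOC(=O)C1
F2 | step 1 | 3-(prop-1-en-2-yl)pentane-1,5-diol | C=C(C)C(CCO)CCO
F3 | step 1 | (3S)-5-hydroxy-3-(prop-1-en-2-yl)pentyl acetate | C=C(C)[C@@H](CCO)CCOC(C)=O
F4 | step 1 | (3R)-5-oxo-3-(prop-1-en-2-yl)pentyl acetate | C=C(C)[C@@H](CC=O)CCOC(C)=O
F5 | step 13 | 1-ethyl 13-methyl (5R,7E,11E)-2-(diethoxyphosphoryl)-8-methyl-12-(4-methylpent-3-en-1-yl)-5-(prop-1-en-2-yl)trideca-7,11-dienedioate | C=C(C)[C@@H](C/C=C(\C)CC/C=C(\CCC=C(C)C)C(=O)OC)CCC(C(=O)OCC)P(=O)(OCC)OCC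
F6 | step 13 | 1-ethyl 13-methyl (5R,7E,11E)-2-{bis[(trimethylsilyl)oxy]phosphoryl}-8-methyl-12-(4-methylpent-3-en-1-yl)-5-(prop-1-en-2-yl)trideca-7,11-dienedioate | C=C(C)[C@@H](C/C=C(\C)CC/C=C(\CCC=C(C)C)C(=O)OC)CCC(C(=O)OCC)P(=O)(O[Si](C)(C)C)O[Si](C)(C)C
F7 | step 13 | 1-ethyl 13-methyl (5R,7E,11E)-2-(dichlorophosphoryl)-8-methyl-12-(4-methylpent-3-en-1-yl)-5-(prop-1-en-2-yl)trideca-7,11-dienedioate | C=C(C)[C@@H](C/C=C(\C)CC/C=C(\CCC=C(C)C)C(=O)OC)CCC(C(=O)OCC)P(=O)(Cl)Cl
F8 | step 16 | 3-(but-3-yn-1-yl)furan | C#CCCc1ccoc1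
F9 | step 16 | ethyl 5-(furan-3-yl)pent-2-ynoate | CCOC(=O)C#CCCc1ccoc1
F10 | step 16 | ethyl (2E)-5-(furan-3-yl)-2-(tributylstannyl)pent-2-enoate | CCOC(=O)/C(=C\CCc1ccoc1)[Sn](CCCC)(CCCC)CCCC
F11 | step 16 | ethyl (2E)-5-(furan-3-yl)-2-iodopent-2-enoate | CCOC(=O)/C(I)=C\CCc1ccoc1
F12 | step 16 | [(3S,5E,9E)-10-(methoxycarbonyl)-6,14-dimethyl-3-(prop-1-en-2-yl)pentadeca-5,9,13-trien-1-yl]zinc iodide | C=C(C)[C@@H](C/C=C(\C)CC/C=C(\CCC=C(C)C)C(=O)OC)CC[Zn]I
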